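**Strategy**

- Cuts, in retrosynthetic order: the C9–C10 bond of the chlorodiene (Stille); the ester C–O bond between C1 and ring oxygen O3′ (Yamaguchi); C12–C13 (allenylstannane addition); then, inside the C13–C23 chain, the C17–O and C18–Cl bonds together (chlorocarbonate cyclisation), C19–C20 (alkenylzinc addition) and C17=C18 (cross-metathesis).
- Forward: 2-deoxy-D-ribose becomes a C13–C17 homoallylic tert-butyl carbonate, is extended to the C13–C23 dienyl carbonate and cyclised. The only ring made, a 1,3-dioxan-2-one spanning O15 and O17, is later exchanged for a silylene. The chain then grows at C12–C13, is converted to the (Z)-bromochloroalkene and is joined at C9–C10 to the stannyl tetraenoate already esterified to the quinic-acid-derived cyclohexane, which is never opened.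
- Enabling feature: O15 and O17 are 1,3-syn on C15–C16–C17, and the C17 hydroxyl and C18 chlorine are anti. This is what anti addition of a C15-tethered carbonate oxygen (to C17) and chlorine (to C18) across an (E)-C17=C18 alkene gives through a six-membered cyclic carbonate.
- Stereochemistry: C14/C15 from 2-deoxy-D-ribose; C19 from a ligand-controlled butenylzinc addition; C17/C18 from the key step; C12 from but-3-yn-2-ol by two anti transfers and C13 by matched Felkin addition; C1′, C3′, C4′ from (−)-quinic acid. Alkene geometries come from hydroboration, Wittig and Horner–Wadsworth–Emmons reactions, anti-hydrochlorination and a stereoretentive Stille coupling.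

Key step: step 7

Remark: locants C1–C23 are those of the target chain (C1 ester carbonyl, C23 ethyl terminus) and C1′–C6′ those of the ring (C1′ bears the carboxyl). The C12, C14 and C18 descriptors change with neighbouring groups although the spatial arrangement does not. DCDMH (1,3-dichloro-5,5-dimethylhydantoin) is assumed to give up its imide (N3) chlorine first.

**Route**

Step 1
Reactants: 1 2-deoxy-D-ribose
Product: 2 (2R,3S)-hex-5-ene-1,2,3-triol
Conditions: Ph3PCH3Br, KOtBu (excess), THF, 0 °C → rt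
Reagents that add atoms: methyltriphenylphosphonium bromide, C[P+](c1ccccc1)(c1ccccc1)c1ccccc1.[Br-]
Why: Wittig methylenation of the lactol through its open-chain aldehyde with excess ylide (the hydroxyls ride through as alkoxides) turns C17 into a vinyl terminus without touching C14 or C15, whose configurations come from the sugar.

Step 2
Reactants: 2 (2R,3S)-hex-5-ene-1,2,3-triol
Product: 3 (1S)-1-[(4R)-2,2-dimethyl-1,3-dioxolan-4-yl]but-3-en-1-ol
Conditions: Me2C(OMe)2, TsOH (cat.), DMF, rt
Reagents that add atoms: 2,2-dimethoxypropane, COC(C)(C)OC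
Why: Acid-catalysed transketalisation selects the terminal 1,2-diol because the erythro C14/C15 diol could only give a cis-disubstituted dioxolane, so the C15 hydroxyl stays free.

Step 3
Reactants: 3 (1S)-1-[(4R)-2,2-dimethyl-1,3-dioxolan-4-yl]but-3-en-1-ol
Product: 4 C13–C17 homoallylic tert-butyl carbonate (15-OBoc; 13,14-acetonide)
Conditions: Boc2O, DMAP, MeCN, rt
Reagents that add atoms: di-tert-butyl dicarbonate, CC(C)(C)OC(=O)OC(=O)OC(C)(C)C
Why: DMAP-catalysed acylation of the secondary alcohol with Boc2O gives the homoallylic tert-butyl carbonate that later serves as the tethered oxygen nucleophile.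

Step 4
Reactants: 4 C13–C17 homoallylic tert-butyl carbonate
Product: 5 C13–C19 (17E)-enal (15-OBoc; 13,14-acetonide)
Conditions: acrolein (5 equiv), second-generation Hoveyda–Grubbs catalyst RuCl2(H2IMes)(=CH-C6H4-2-OiPr) (5 mol %), CH2Cl2, 40 °C
Reagents that add atoms: acrolein, C=CC=O
Why: Olefin cross-metathesis of the terminal alkene with acrolein, an electron-poor partner that homodimerises slowly, gives the conjugated (E)-enal under thermodynamic control and brings in C18 and C19.

Step 5
Reactants: 5 C13–C19 (17E)-enal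
Product: 6 C13–C23 dienol (19-OH; 15-OBoc; 13,14-acetonide; 19S,20E)
Conditions: 1-butyne, Cy2BH, toluene, 0 °C → rt; ZnMe2, −78 °C; (−)-MIB (10 mol %), then 5, −30 → −10 °C; aq. NH4Cl
Reagents that add atoms: 1-butyne, CCC#C
Why: Catalytic asymmetric alkenylzinc 1,2-addition: syn hydroboration of 1-butyne fixes the (20E) geometry, boron-to-zinc exchange gives the butenyl(methyl)zinc, and the zinc aminoalkoxide of (−)-MIB delivers the alkenyl group to the Si face of the aldehyde, setting C19 as S under ligand control since C15 is too remote to bias the addition.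

Step 6
Reactants: 6 C13–C23 dienol
Product: 7 C13–C23 dienyl carbonate (19-OTES; 15-OBoc; 13,14-acetonide)
Conditions: TESCl, imidazole, CH2Cl2, 0 °C
Reagents that add atoms: chlorotriethylsilane, CC[Si](Cl)(CC)CC
Why: Standard silylation of the secondary bis-allylic alcohol; the TES ether masks O19 as a competing nucleophile in the next step and can later be removed without touching the other groups.

Step 7
Reactants: 7 C13–C23 dienyl carbonate
Product: 8 chloro carbonate (15,17-cyclic carbonate; 18-Cl; 19-OTES; 13,14-acetonide; 17R,18R)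
Conditions: DCDMH (1.1 equiv), CH2Cl2, −78 → −40 °C, dark
Reagents that add atoms: 1,3-dichloro-5,5-dimethylhydantoin, CC1(C)N(Cl)C(=O)N(Cl)C1=O
Why: Proposed new method: DCDMH transfers an electrophilic chlorine to the (E)-C17=C18 alkene while the carbonyl oxygen of the C15 tert-butyl carbonate attacks C17 from the opposite face, and the resulting 2-tert-butoxy-1,3-dioxan-2-ylium ion loses isobutene to leave the cyclic carbonate. The closest known reactions are the iodo- and bromocarbonate cyclisations of homoallylic tert-butyl carbonates to cis-4,6-disubstituted 1,3-dioxan-2-ones and the chlorolactonisations and chlorocyclisations of alkenoic acids and unsaturated carbamates with N-chlorohydantoins. The dioxanone ring closes in the 6-exo-trig mode. C17 is controlled by C15 through a chair-like transition state with the C14 dioxolanyl group equatorial (15,17-syn), and C18 follows stereospecifically from anti addition across the (E)-alkene. The step needs regioselectivity for oxygen at C17, secured by the six-membered closure and by the electron-withdrawing C19 silyloxy group next to C18, and chemoselectivity over C20=C21, secured because only C17=C18 has a tethered nucleophile that assists chlorine transfer. Low temperature and darkness hold back radical chlorination at the doubly allylic C19–H.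

Step 8
Reactants: 8 chloro carbonate
Product: 9 15,17-diol (18-Cl; 19-OTES; 13,14-acetonide)
Conditions: iBu2AlH (4 equiv), CH2Cl2, −78 → −20 °C; aq. KNaC4H4O6 (Rochelle salt)
Reagents that add atoms: none
Why: Hydride reduction of the cyclic carbonate (DIBAL-H reduction, the carbonyl carbon leaving as methanol) releases the 15,17-diol as aluminium alkoxides that are too weakly basic at low temperature to close the C17/C18 chlorohydrin to an epoxide, while the TES ether, acetonide and alkyl chloride are inert.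

Step 9
Reactants: 9 15,17-diol
Product: 10 15,17-O-di-tert-butylsilylene (18-Cl; 19-OTES; 13,14-acetonide)
Conditions: tBu2Si(OTf)2, 2,6-lutidine, CH2Cl2, 0 °C
Reagents that add atoms: di-tert-butylsilyl bis(trifluoromethanesulfonate), CC(C)(C)[Si](OS(=O)(=O)C(F)(F)F)(OS(=O)(=O)C(F)(F)F)C(C)(C)C
Why: Silylene formation with the bis-triflate bridges the syn-1,3-diol as a six-membered 1,3-dioxa-2-silinane with both substituents equatorial, a fluoride-labile replacement for the carbonate.

Step 10
Reactants: 10 15,17-O-di-tert-butylsilylene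
Product: 11 19-alcohol (15,17-silylene; 18-Cl; 13,14-acetonide)
Conditions: PPTS (cat.), MeOH/CH2Cl2, 0 °C
Reagents that add atoms: none
Why: Mild acid-catalysed methanolysis cleaves the secondary TES ether far faster than the di-tert-butylsilylene or, at 0 °C, the terminal acetonide.

Step 11
Reactants: 11 19-alcohol
Product: 13 19-carbamate (15,17-silylene; 18-Cl; 13,14-acetonide), via N-trichloroacetyl carbamate 12 (not isolated)
Conditions: Cl3CC(O)NCO, CH2Cl2, 0 °C; then neutral Al2O3, rt
Reagents that add atoms: trichloroacetyl isocyanate, O=C=NC(=O)C(Cl)(Cl)Cl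
Why: Addition of the hindered alcohol to the highly electrophilic acyl isocyanate followed by hydrolysis of the trichloroacetyl group on neutral alumina gives the primary carbamate (carbamoylation) without any base that could act on the chloride.

Step 12
Reactants: 13 19-carbamate
Product: 14 13,14-diol (19-carbamate; 15,17-silylene; 18-Cl)
Conditions: AcOH/H2O (4:1), 40 °C
Reagents that add atoms: none
Why: Acid hydrolysis of the terminal isopropylidene acetal; the silylene of a 1,3-diol, the carbamate and the secondary chloride tolerate aqueous acetic acid.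

Step 13
Reactants: 14 13,14-diol
Product: 15 13,14-bis-TBS ether
Conditions: TBSOTf, 2,6-lutidine, CH2Cl2, −78 → 0 °C
Reagents that add atoms: tert-butyldimethylsilyl trifluoromethanesulfonate, CC(C)(C)[Si](C)(C)OS(=O)(=O)C(F)(F)F
Why: Silylation of both hydroxyls with the silyl triflate; a transient N-silyl carbamate reverts on aqueous work-up.

Step 14
Reactants: 15 13,14-bis-TBS ether
Product: 16 13-alcohol (14-OTBS)
Conditions: CSA (cat.), MeOH/CH2Cl2, 0 °C
Reagents that add atoms: none
Why: Acid-catalysed methanolysis distinguishes the unhindered primary TBS ether from the flanked secondary one (selective desilylation).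

Step 15
Reactants: 16 13-alcohol
Product: 17 C13 aldehyde (14-OTBS; 15,17-silylene; 18-Cl; 19-carbamate)
Conditions: Dess–Martin periodinane, pyridine, CH2Cl2, 0 °C → rt
Reagents that add atoms: none
Why: Dess–Martin oxidation under buffered conditions gives the α-silyloxy aldehyde without epimerising C14, and it is used at once.

Step 16
Reactants: 18 but-3-yn-2-ol
Product: 19 but-3-yn-2-yl methanesulfonate
Conditions: MsCl, Et3N, CH2Cl2, −78 °C
Reagents that add atoms: methanesulfonyl chloride, CS(=O)(=O)Cl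
Why: Sulfonylation at oxygen leaves the propargylic stereocentre untouched (configuration retained).

Step 17
Reactants: 19 but-3-yn-2-yl methanesulfonate
Product: 20 tributyl(buta-1,2-dien-1-yl)stannane
Conditions: Bu3SnH, LiN(iPr)2, THF, −78 °C; CuBr·SMe2; then 19, −78 °C
Reagents that add atoms: tributyltin hydride, CCCC[SnH](CCCC)CCCC
Why: anti SN2′ displacement of the propargylic mesylate by the stannylcuprate transfers the central chirality of the mesylate to the axis of the allene.

Step 18
Reactants: 17 C13 aldehyde; 20 tributyl(buta-1,2-dien-1-yl)stannane (the enantiomer that furnishes the 12S,13R alcohol)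
Product: 21 C10–C23 homopropargylic alcohol (13-OH; 12-methyl; terminal alkyne)
Conditions: BF3·OEt2, CH2Cl2, −78 °C
Reagents that add atoms: none
Why: Lewis acid-promoted SE2′ addition of the allenylstannane through an open transition state: C13 is attacked by the allene terminus anti to tin so the chiral axis sets C12, the syn methyl/hydroxyl preference of this reaction sets C13, and that face is also the Felkin–Anh face of the α-silyloxy aldehyde (13,14-anti), so reagent and substrate control are matched.

Step 19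
Reactants: 21 C10–C23 homopropargylic alcohol
Product: 22 13-TBS ether (terminal alkyne)
Conditions: TBSOTf, 2,6-lutidine, CH2Cl2, −78 → 0 °C
Reagents that add atoms: tert-butyldimethylsilyl trifluoromethanesulfonate, CC(C)(C)[Si](C)(C)OS(=O)(=O)C(F)(F)F
Why: Silylation of the hindered secondary alcohol with the silyl triflate keeps the homopropargylic oxygen from adding to the alkyne under palladium in step 21.

Step 20
Reactants: 22 13-TBS ether
Product: 23 C10 bromoalkyne
Conditions: NBS, AgNO3 (10 mol %), acetone, rt, dark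
Reagents that add atoms: N-bromosuccinimide, O=C1CCC(=O)N1Br
Why: Silver-catalysed electrophilic bromination of the terminal alkyne via the silver acetylide is much faster than attack of NBS on the inductively deactivated C20=C21 alkene.

Step 21
Reactants: 23 C10 bromoalkyne
Product: 24 (10Z)-10-bromo-11-chloroalkene
Conditions: Pd(OAc)2 (5 mol %), LiCl, AcOH/MeCN, rt
Reagents that add atoms: lithium chloride, [Li+].[Cl-]
Why: Palladium-catalysed hydrochlorination of a 1-bromoalkyne: chloride adds to C11 of the alkyne activated by divalent palladium on the face opposite the metal (trans-chloropalladation) and acetic acid cleaves the C10–Pd bond with retention, so H and Cl end up anti and the (Z)-1-bromo-2-chloroalkene results.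

Step 22
Reactants: 25 (−)-quinic acid
Product: 26 3,4-O-isopropylidenequinic acid 1,5-lactone
Conditions: Me2C(OMe)2, TsOH (cat.), acetone, reflux
Reagents that add atoms: 2,2-dimethoxypropane, COC(C)(C)OC
Why: Acid-catalysed acetalisation of the cis-3,4-diol with concomitant lactonisation of the carboxyl onto the cis C5 hydroxyl, the standard entry from quinic acid that differentiates all four hydroxyls.

Step 23
Reactants: 26 3,4-O-isopropylidenequinic acid 1,5-lactone
Product: 27 1-O-(imidazol-1-ylthiocarbonyl) derivative of 26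
Conditions: (imidazol-1-yl)2C=S, DMAP, ClCH2CH2Cl, reflux
Reagents that add atoms: 1,1′-thiocarbonyldiimidazole, S=C(n1ccnc1)n1ccnc1
Why: Thioacylation of the remaining tertiary hydroxyl (first half of the Barton–McCombie deoxygenation); the bridgehead position in the bicyclic lactone rules out elimination.

Step 24
Reactants: 27 1-O-(imidazol-1-ylthiocarbonyl) derivative
Product: 28 1-deoxy-3,4-O-isopropylidenequinic acid 1,5-lactone (H at C1 where the hydroxyl was)
Conditions: Bu3SnH, AIBN (cat.), toluene, 110 °C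
Reagents that add atoms: none
Why: Barton–McCombie radical deoxygenation: the carbonyl-stabilised C1 radical is held in the bicyclic lactone and can accept hydrogen only where the oxygen left, so the carboxyl stays cis to O5 and trans to the 3,4-dioxygen pair.

Step 25
Reactants: 28 1-deoxy lactone
Product: 29 2-(trimethylsilyl)ethyl (1S,3R,4S,5R)-5-hydroxy-3,4-(isopropylidenedioxy)cyclohexane-1-carboxylate
Conditions: Me3SiCH2CH2OH (solvent), NaH (0.1 equiv), 0 °C; AcOH quench
Reagents that add atoms: 2-(trimethylsilyl)ethanol, C[Si](C)(C)CCO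
Why: Alkoxide-catalysed transesterification of the strained lactone with the alcohol as solvent, as in the methanolysis of quinic lactones, run cold and quenched with acid so that the now enolisable C1 is not epimerised.

Step 26
Reactants: 29 5-hydroxy ester
Product: 30 5-O-(imidazol-1-ylthiocarbonyl) derivative of 29
Conditions: (imidazol-1-yl)2C=S, DMAP (cat.), CH2Cl2, 40 °C
Reagents that add atoms: 1,1′-thiocarbonyldiimidazole, S=C(n1ccnc1)n1ccnc1
Why: Thioacylation of the freed secondary C5 hydroxyl gives the Barton–McCombie precursor.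

Step 27
Reactants: 30 5-O-(imidazol-1-ylthiocarbonyl) derivative
Product: 31 2-(trimethylsilyl)ethyl (1S,3R,4S)-3,4-(isopropylidenedioxy)cyclohexane-1-carboxylate
Conditions: Bu3SnH, AIBN (cat.), toluene, 110 °C
Reagents that add atoms: none
Why: Barton–McCombie deoxygenation of the secondary thiocarbonyl derivative removes the last superfluous oxygen, and C5 becomes a methylene so no stereocentre is at stake.

Step 28
Reactants: 31 acetonide ester
Product: 32 2-(trimethylsilyl)ethyl (1S,3R,4S)-3,4-dihydroxycyclohexane-1-carboxylate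
Conditions: AcOH/H2O (4:1), 50 °C
Reagents that add atoms: none
Why: Acid hydrolysis of the ring-fused acetonide; the 2-(trimethylsilyl)ethyl ester survives aqueous acetic acid.

Step 29
Reactants: 32 cis-diol ester
Product: 33 2-(trimethylsilyl)ethyl (1S,3R,4S)-4-(tert-butyldimethylsilyloxy)-3-hydroxycyclohexane-1-carboxylate
Conditions: TBSCl, imidazole, DMF, 0 °C
Reagents that add atoms: tert-butyldimethylsilyl chloride, CC(C)(C)[Si](C)(C)Cl
Why: Regioselective silylation of the cis-diol: with the ester equatorial the C4′ hydroxyl is equatorial and the C3′ hydroxyl axial, so the bulky silyl chloride takes O4′ and leaves O3′ for the ester.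

Step 30
Reactants: 34 propargyl alcohol
Product: 35 (E)-3-(tributylstannyl)prop-2-en-1-ol
Conditions: Bu3SnH, AIBN (cat.), neat, 80 °C
Reagents that add atoms: tributyltin hydride, CCCC[SnH](CCCC)CCCC
Why: Radical hydrostannation of the terminal alkyne gives mainly the (E)-β-stannyl allylic alcohol under equilibrating conditions, and the minor isomers are removed by chromatography.

Step 31
Reactants: 35 (E)-3-(tributylstannyl)prop-2-en-1-ol
Product: 36 (E)-3-(tributylstannyl)prop-2-enal
Conditions: MnO2, CH2Cl2, rt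
Reagents that add atoms: none
Why: MnO2 oxidises the allylic alcohol selectively and does not touch the vinylstannane.

Step 32
Reactants: 36 (E)-3-(tributylstannyl)prop-2-enal
Product: 37 (2E,4E)-2-methyl-5-(tributylstannyl)penta-2,4-dienal
Conditions: Ph3P=C(CH3)CHO, toluene, 80 °C
Reagents that add atoms: 2-(triphenylphosphoranylidene)propanal, CC(C=O)=P(c1ccccc1)(c1ccccc1)c1ccccc1
Why: Wittig olefination with the stabilised α-formyl ylide is E-selective and delivers the trisubstituted C6=C7 alkene with the C6 methyl.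

Step 33
Reactants: 37 (2E,4E)-2-methyl-5-(tributylstannyl)penta-2,4-dienal
Product: 38 ethyl (2E,4E,6E,8E)-6-methyl-9-(tributylstannyl)nona-2,4,6,8-tetraenoate
Conditions: (EtO)2P(O)CH2CH=CHCO2Et, LiN(SiMe3)2, THF, −78 → 0 °C
Reagents that add atoms: triethyl 4-phosphonocrotonate, CCOC(=O)/C=C/CP(=O)(OCC)OCC
Why: Vinylogous Horner–Wadsworth–Emmons olefination with the lithiated phosphonocrotonate forms the C4=C5 alkene E-selectively and brings the (2E) alkene with it.

Step 34
Reactants: 38 ethyl tetraenoate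
Product: 39 (2E,4E,6E,8E)-6-methyl-9-(tributylstannyl)nona-2,4,6,8-tetraenoic acid
Conditions: LiOH, THF/MeOH/H2O, rt; AcOH to pH 5
Reagents that add atoms: lithium hydroxide, [Li+].[OH-]
Why: Saponification of the ethyl ester with work-up at pH 5, mild enough to avoid protodestannylation of the dienylstannane terminus.

Step 35
Reactants: 39 stannyl tetraenoic acid; 33 ring alcohol
Product: 41 C1–C9 stannyl tetraenoate of the (1S,3R,4S)-cyclohexanol 33, via mixed anhydride 40 (not isolated)
Conditions: 2,4,6-Cl3C6H2COCl, Et3N, toluene, rt; then 33, DMAP, rt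
Reagents that add atoms: none
Why: Yamaguchi esterification through the mixed 2,4,6-trichlorobenzoic anhydride and its acylpyridinium acylates the hindered axial C3′ hydroxyl without migration of the neighbouring TBS group or isomerisation of the tetraene.

Step 36
Reactants: 24 (10Z)-10-bromo-11-chloroalkene; 41 stannyl tetraenoate
Product: 42 fully protected target (13,14-bis-OTBS; 15,17-silylene; 4′-OTBS; 2-(trimethylsilyl)ethyl ester)
Conditions: Pd2(dba)3 (dba = dibenzylideneacetone; 5 mol %), AsPh3 (40 mol %), NMP, rt, dark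
Reagents that add atoms: none
Why: Stille coupling: zerovalent palladium inserts into the C–Br bond much faster than into the vinylic C–Cl bond or the allylic carbamate, and transmetalation and reductive elimination proceed with retention, so the (8E) and (10Z) geometries are carried into the pentaene.

Step 37
Reactants: 42 fully protected target
Product: 43 2-(trimethylsilyl)ethyl ester of the target (all hydroxyls free)
Conditions: HF·pyridine, pyridine, THF, 0 °C → rt
Reagents that add atoms: none
Why: Buffered HF·pyridine cleaves the three TBS ethers and the silylene as silyl fluorides (fluoride-mediated desilylation) under mildly acidic conditions that leave chlorohydrin, carbamate, polyene ester and the 2-(trimethylsilyl)ethyl ester intact.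

Step 38
Reactants: 43 2-(trimethylsilyl)ethyl ester of the target
Product: 44 target CNP0164989.3
Conditions: Bu4NF, AcOH (1:1), THF, 0 °C → rt
Reagents that add atoms: none
Why: Fluoride attacks the trimethylsilyl group and the ester fragments to the carboxylate, ethylene and Me3SiF (β-elimination of a 2-silylethyl ester), and the acetic acid buffer prevents epoxide closure of the chlorohydrin and acyl migration on the ring.

**Compound list**

1 | 2-deoxy-D-ribose (open-chain form drawn) | O=CC[C@H](O)[C@H](O)CO | starting material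
2 | (2R,3S)-hex-5-ene-1,2,3-triol | C=CC[C@H](O)[C@H](O)CO | intermediate
3 | (1S)-1-[(4R)-2,2-dimethyl-1,3-dioxolan-4-yl]but-3-en-1-ol | C=CC[C@H](O)[C@H]1COC(C)(C)O1 | intermediate
4 | tert-butyl (1S)-1-[(4R)-2,2-dimethyl-1,3-dioxolan-4-yl]but-3-en-1-yl carbonate (C13–C17; 14R,15S) | C=CC[C@H](OC(=O)OC(C)(C)C)[C@H]1COC(C)(C)O1 | intermediate
5 | tert-butyl (1S,3E)-1-[(4R)-2,2-dimethyl-1,3-dioxolan-4-yl]-5-oxopent-3-en-1-yl carbonate (C13–C19 enal) | O=C/C=C/C[C@H](OC(=O)OC(C)(C)C)[C@H]1COC(C)(C)O1 | intermediate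
6 | C13–C23 dienol; 15-OBoc; 13,14-O-isopropylidene; 19-OH (14R,15S,17E,19S,20E) | CC/C=C/[C@H](O)/C=C/C[C@H](OC(=O)OC(C)(C)C)[C@H]1COC(C)(C)O1 | intermediate
7 | C13–C23 dienyl carbonate; 15-OBoc; 13,14-O-isopropylidene; 19-OTES (14R,15S,17E,19S,20E) | CC/C=C/[C@H](O[Si](CC)(CC)CC)/C=C/C[C@H](OC(=O)OC(C)(C)C)[C@H]1COC(C)(C)O1 | intermediate
8 | chloro carbonate: 15,17-cyclic carbonate (cis-4,6-disubstituted 1,3-dioxan-2-one); 18-Cl; 19-OTES; 13,14-O-isopropylidene (14R,15S,17R,18R,19S,20E) | CC/C=C/[C@H](O[Si](CC)(CC)CC)[C@H](Cl)[C@H]1C[C@H](OC(=O)O1)[C@H]2COC(C)(C)O2 | intermediate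
9 | 15,17-diol; 18-Cl; 19-OTES; 13,14-O-isopropylidene (14R,15S,17R,18R,19S,20E) | CC/C=C/[C@H](O[Si](CC)(CC)CC)[C@H](Cl)[C@H](O)C[C@H](O)[C@H]1COC(C)(C)O1 | intermediate
10 | 15,17-O-di-tert-butylsilylene; 18-Cl; 19-OTES; 13,14-O-isopropylidene (14R,15S,17R,18R,19S,20E) | CC/C=C/[C@H](O[Si](CC)(CC)CC)[C@H](Cl)[C@H]1C[C@H](O[Si](C(C)(C)C)(C(C)(C)C)O1)[C@H]2COC(C)(C)O2 | intermediate
11 | 19-alcohol; 15,17-silylene; 18-Cl; 13,14-O-isopropylidene (14R,15S,17R,18S,19S,20E) | CC/C=C/[C@H](O)[C@H](Cl)[C@H]1C[C@H](O[Si](C(C)(C)C)(C(C)(C)C)O1)[C@H]2COC(C)(C)O2 | intermediate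
12 | N-trichloroacetyl carbamate of 11 (same configuration) | CC/C=C/[C@H](OC(=O)NC(=O)C(Cl)(Cl)Cl)[C@H](Cl)[C@H]1C[C@H](O[Si](C(C)(C)C)(C(C)(C)C)O1)[C@H]2COC(C)(C)O2 | intermediate (not isolated)
13 | 19-carbamate; 15,17-silylene; 18-Cl; 13,14-O-isopropylidene (14R,15S,17R,18S,19S,20E) | CC/C=C/[C@H](OC(N)=O)[C@H](Cl)[C@H]1C[C@H](O[Si](C(C)(C)C)(C(C)(C)C)O1)[C@H]2COC(C)(C)O2 | intermediate
14 | 13,14-diol; 19-carbamate; 15,17-silylene; 18-Cl (14R,15S,17R,18S,19S,20E) | CC/C=C/[C@H](OC(N)=O)[C@H](Cl)[C@H]1C[C@H](O[Si](C(C)(C)C)(C(C)(C)C)O1)[C@H](O)CO | intermediate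
15 | 13,14-bis-TBS ether of 14 (14R,15S,17R,18S,19S,20E) | CC/C=C/[C@H](OC(N)=O)[C@H](Cl)[C@H]1C[C@H](O[Si](C(C)(C)C)(C(C)(C)C)O1)[C@H](O[Si](C)(C)C(C)(C)C)CO[Si](C)(C)C(C)(C)C | intermediate
16 | 13-alcohol; 14-OTBS (14R,15S,17R,18S,19S,20E) | CC/C=C/[C@H](OC(N)=O)[C@H](Cl)[C@H]1C[C@H](O[Si](C(C)(C)C)(C(C)(C)C)O1)[C@H](O[Si](C)(C)C(C)(C)C)CO | intermediate
17 | C13 aldehyde; 14-OTBS; 15,17-silylene; 18-Cl; 19-carbamate (14S,15S,17R,18S,19S,20E) | CC/C=C/[C@H](OC(N)=O)[C@H](Cl)[C@H]1C[C@H](O[Si](C(C)(C)C)(C(C)(C)C)O1)[C@H](O[Si](C)(C)C(C)(C)C)C=O | intermediate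
18 | but-3-yn-2-ol (one enantiomer; stereochemistry of 18–20 not shown) | C#CC(C)O | starting material
19 | but-3-yn-2-yl methanesulfonate | C#CC(C)OS(C)(=O)=O | intermediate
20 | tributyl(buta-1,2-dien-1-yl)stannane | CCCC[Sn](CCCC)(CCCC)C([H])=C=C([H])C | intermediate
21 | C10–C23 homopropargylic alcohol; 13-OH; 14-OTBS (12S,13R,14R,15S,17R,18S,19S,20E) | CC/C=C/[C@H](OC(N)=O)[C@H](Cl)[C@H]1C[C@H](O[Si](C(C)(C)C)(C(C)(C)C)O1)[C@H](O[Si](C)(C)C(C)(C)C)[C@H](O)[C@@H](C)C#C | intermediate
22 | 13-TBS ether of 21 (12S,13R,14S,15S,17R,18S,19S,20E) | CC/C=C/[C@H](OC(N)=O)[C@H](Cl)[C@H]1C[C@H](O[Si](C(C)(C)C)(C(C)(C)C)O1)[C@H](O[Si](C)(C)C(C)(C)C)[C@H](O[Si](C)(C)C(C)(C)C)[C@@H](C)C#C | intermediate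
23 | C10 bromoalkyne (12S,13R,14S,15S,17R,18S,19S,20E) | CC/C=C/[C@H](OC(N)=O)[C@H](Cl)[C@H]1C[C@H](O[Si](C(C)(C)C)(C(C)(C)C)O1)[C@H](O[Si](C)(C)C(C)(C)C)[C@H](O[Si](C)(C)C(C)(C)C)[C@@H](C)C#CBr | intermediate
24 | (10Z)-10-bromo-11-chloroalkene (10Z,12R,13R,14S,15S,17R,18S,19S,20E) | CC/C=C/[C@H](OC(N)=O)[C@H](Cl)[C@H]1C[C@H](O[Si](C(C)(C)C)(C(C)(C)C)O1)[C@H](O[Si](C)(C)C(C)(C)C)[C@H](O[Si](C)(C)C(C)(C)C)[C@@H](C)/C(Cl)=C/Br | intermediate
25 | (−)-quinic acid, (1S,3R,4S,5R) | O[C@@H]1C[C@@](O)(C(=O)O)C[C@@H](O)[C@@H]1O | starting material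
26 | 3,4-O-isopropylidenequinic acid 1,5-lactone (quinic acid numbering; all centres as in 25) | CC1(C)O[C@@H]2C[C@]3(O)C[C@@H](OC3=O)[C@@H]2O1 | intermediate
27 | 1-O-(imidazol-1-ylthiocarbonyl) derivative of 26 | CC1(C)O[C@@H]2C[C@]3(OC(=S)n4ccnc4)C[C@@H](OC3=O)[C@@H]2O1 | intermediate
28 | 1-deoxy-3,4-O-isopropylidenequinic acid 1,5-lactone (H at C1; carboxyl cis to O5) | CC1(C)O[C@@H]2C[C@@H]3C[C@@H](OC3=O)[C@@H]2O1 | intermediate
29 | 2-(trimethylsilyl)ethyl (1S,3R,4S,5R)-5-hydroxy-3,4-(isopropylidenedioxy)cyclohexane-1-carboxylate | CC1(C)O[C@@H]2C[C@@H](C(=O)OCC[Si](C)(C)C)C[C@@H](O)[C@@H]2O1 | intermediate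
30 | 5-O-(imidazol-1-ylthiocarbonyl) derivative of 29 | CC1(C)O[C@@H]2C[C@@H](C(=O)OCC[Si](C)(C)C)C[C@@H](OC(=S)n3ccnc3)[C@@H]2O1 | intermediate
31 | 2-(trimethylsilyl)ethyl (1S,3R,4S)-3,4-(isopropylidenedioxy)cyclohexane-1-carboxylate | CC1(C)O[C@@H]2C[C@@H](C(=O)OCC[Si](C)(C)C)CC[C@@H]2O1 | intermediate
32 | 2-(trimethylsilyl)ethyl (1S,3R,4S)-3,4-dihydroxycyclohexane-1-carboxylate | O[C@@H]1C[C@@H](C(=O)OCC[Si](C)(C)C)CC[C@@H]1O | intermediate
33 | 2-(trimethylsilyl)ethyl (1S,3R,4S)-4-(tert-butyldimethylsilyloxy)-3-hydroxycyclohexane-1-carboxylate | O[C@@H]1C[C@@H](C(=O)OCC[Si](C)(C)C)CC[C@@H]1O[Si](C)(C)C(C)(C)C | intermediate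
34 | propargyl alcohol | C#CCO | starting material
35 | (E)-3-(tributylstannyl)prop-2-en-1-ol | CCCC[Sn](CCCC)(CCCC)/C=C/CO | intermediate
36 | (E)-3-(tributylstannyl)prop-2-enal | CCCC[Sn](CCCC)(CCCC)/C=C/C=O | intermediate
37 | (2E,4E)-2-methyl-5-(tributylstannyl)penta-2,4-dienal | CCCC[Sn](CCCC)(CCCC)/C=C/C=C(C)/C=O | intermediate
38 | ethyl (2E,4E,6E,8E)-6-methyl-9-(tributylstannyl)nona-2,4,6,8-tetraenoate | CCCC[Sn](CCCC)(CCCC)/C=C/C=C(C)/C=C/C=C/C(=O)OCC | intermediate
39 | (2E,4E,6E,8E)-6-methyl-9-(tributylstannyl)nona-2,4,6,8-tetraenoic acid | CCCC[Sn](CCCC)(CCCC)/C=C/C=C(C)/C=C/C=C/C(=O)O | intermediate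
40 | mixed anhydride of 39 with 2,4,6-trichlorobenzoic acid | CCCC[Sn](CCCC)(CCCC)/C=C/C=C(C)/C=C/C=C/C(=O)OC(=O)c1c(Cl)cc(Cl)cc1Cl | intermediate (not isolated)
41 | C1–C9 stannyl tetraenoate of 33, ester at O3′ (2E,4E,6E,8E; 1′S,3′R,4′S) | CCCC[Sn](CCCC)(CCCC)/C=C/C=C(C)/C=C/C=C/C(=O)O[C@@H]1C[C@@H](C(=O)OCC[Si](C)(C)C)CC[C@@H]1O[Si](C)(C)C(C)(C)C | intermediate
42 | fully protected target (2E,4E,6E,8E,10Z,12R,13R,14S,15S,17R,18S,19S,20E; 1′S,3′R,4′S) | CC/C=C/[C@H](OC(N)=O)[C@H](Cl)[C@H]1C[C@H](O[Si](C(C)(C)C)(C(C)(C)C)O1)[C@H](O[Si](C)(C)C(C)(C)C)[C@H](O[Si](C)(C)C(C)(C)C)[C@@H](C)/C(Cl)=C/C=C/C=C(C)/C=C/C=C/C(=O)O[C@@H]1C[C@@H](C(=O)OCC[Si](C)(C)C)CC[C@@H]1O[Si](C)(C)C(C)(C)C | intermediate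
43 | 2-(trimethylsilyl)ethyl ester of the target (12R,13R,14S,15S,17R,18R,19S; 1′S,3′R,4′S) | CC/C=C/[C@H](OC(N)=O)[C@H](Cl)[C@H](O)C[C@H](O)[C@H](O)[C@H](O)[C@@H](C)/C(Cl)=C/C=C/C=C(C)/C=C/C=C/C(=O)O[C@@H]1C[C@@H](C(=O)OCC[Si](C)(C)C)CC[C@@H]1O | intermediate
44 | CNP0164989.3 (2E,4E,6E,8E,10Z,12R,13R,14S,15S,17R,18R,19S,20E; 1′S,3′R,4′S) | CC/C=C/[C@H](OC(N)=O)[C@H](Cl)[C@H](O)C[C@H](O)[C@H](O)[C@H](O)[C@@H](C)/C(Cl)=C/C=C/C=C(C)/C=C/C=C/C(=O)O[C@@H]1C[C@@H](C(=O)O)CC[C@@H]1O | target

**Totals**

Total step count: 38. Longest linear sequence: 22 steps (steps 1–15, 18–21, 36–38).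

**Steps most likely to fail**

1. Step 7 (Proposed new method). Chlorine transfer may not be channelled through the tether: attack on C20=C21, radical chlorination at the doubly allylic C19–H, 7-endo closure, or an eroded 15,17-syn preference because chloronium formation is less reversible than iodonium formation. The fallback uses known chemistry and sets out from 7. The iodine variant of the same closure (IBr, toluene, −85 °C) should give the iodocarbonate F1 with the same 15,17-syn, 17,18-anti arrangement. K2CO3 in MeOH then cleaves the carbonate and lets the C17 alkoxide displace iodide with inversion, giving the trans-17,18-epoxy-15-ol F2. A chlorotitanium alkoxide (Ti(OiPr)3Cl), bound to the free C15 hydroxyl and chelating the epoxide oxygen in a six-membered ring, then delivers chloride to C18 with a second inversion. This gives diol 9, where the route is rejoined; the regiochemistry of this last opening rests on the chelation and is the weak point of the detour.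

2. Step 21. Chloropalladation may be slow or non-regioselective on the branched, heavily functionalised bromoalkyne, or divalent palladium may instead engage the allylic carbamate (1,3-transposition). The fallback sets out from 21 and 41 and changes both the C9–C10 bond formation and the way chlorine is installed. Iododestannylation of 41 (I2, CH2Cl2, 0 °C) gives the tetraenyl iodide F3. Sonogashira coupling with the free homopropargylic alcohol 21 (Pd(PPh3)4, CuI, iPr2NH) gives the enyne F4. Hydroxyl-directed trans-hydrostannation ([Cp*RuCl]4, Bu3SnH, CH2Cl2) places tin on C11 and hydrogen on C10 anti to it, giving the C11 stannane F5. Chlorodestannation with retention (CuCl2, 2,6-lutidine, THF) gives the 13-hydroxy (10Z)-chloropentaene F6. HF·pyridine as in step 37 then gives 43, where the route is rejoined.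

3. Step 5. Facial selectivity at the unbranched enal may be poor (uncatalysed background addition), leaving a C19 epimer mixture that is hard to separate. The fallback sets out from 5 and separates carbon–carbon bond formation from control of the alkene geometry. Zinc alkynylide addition under ProPhenol catalysis (1-butyne, ZnMe2, the ProPhenol enantiomer that directs the alkynyl group to the Si face) gives the enynol F7. Ruthenium-catalysed trans-hydrosilylation ([Cp*Ru(MeCN)3]PF6, (EtO)3SiH) gives the (Z)-vinylsilane F8. Protodesilylation with retention (AgF, THF/MeOH/H2O) gives the (20E)-dienol 6, where the route is rejoined.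

**Further compounds**

F1 | step 7 | iodocarbonate: 15,17-cyclic carbonate; 18-iodo; 19-OTES; 13,14-O-isopropylidene | CC/C=C/[C@H](O[Si](CC)(CC)CC)[C@H](I)[C@H]1C[C@H](OC(=O)O1)[C@H]2COC(C)(C)O2
F2 | step 7 | trans-17,18-epoxy-15-ol; 19-OTES; 13,14-O-isopropylidene | CC/C=C/[C@H](O[Si](CC)(CC)CC)[C@H]1O[C@@H]1C[C@H](O)[C@H]2COC(C)(C)O2
F3 | step 21 | C1–C9 tetraenyl iodide ester of 33 | I/C=C/C=C(C)/C=C/C=C/C(=O)O[C@@H]1C[C@@H](C(=O)OCC[Si](C)(C)C)CC[C@@H]1O[Si](C)(C)C(C)(C)C
F4 | step 21 | C10–C11 enyne with free 13-OH | CC/C=C/[C@H](OC(N)=O)[C@H](Cl)[C@H]1C[C@H](O[Si](C(C)(C)C)(C(C)(C)C)O1)[C@H](O[Si](C)(C)C(C)(C)C)[C@H](O)[C@@H](C)C#C/C=C/C=C(C)/C=C/C=C/C(=O)O[C@@H]2C[C@@H](C(=O)OCC[Si](C)(C)C)CC[C@@H]2O[Si](C)(C)C(C)(C)C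
F5 | step 21 | C11 tributylstannyl pentaene with free 13-OH | CC/C=C/[C@H](OC(N)=O)[C@H](Cl)[C@H]1C[C@H](O[Si](C(C)(C)C)(C(C)(C)C)O1)[C@H](O[Si](C)(C)C(C)(C)C)[C@H](O)[C@@H](C)/C([Sn](CCCC)(CCCC)CCCC)=C/C=C/C=C(C)/C=C/C=C/C(=O)O[C@@H]2C[C@@H](C(=O)OCC[Si](C)(C)C)CC[C@@H]2O[Si](C)(C)C(C)(C)C
F6 | step 21 | 13-hydroxy (10Z)-11-chloropentaene (14-OTBS; 15,17-silylene; 4′-OTBS; 2-(trimethylsilyl)ethyl ester) | CC/C=C/[C@H](OC(N)=O)[C@H](Cl)[C@H]1C[C@H](O[Si](C(C)(C)C)(C(C)(C)C)O1)[C@H](O[Si](C)(C)C(C)(C)C)[C@H](O)[C@@H](C)/C(Cl)=C/C=C/C=C(C)/C=C/C=C/C(=O)O[C@@H]2C[C@@H](C(=O)OCC[Si](C)(C)C)CC[C@@H]2O[Si](C)(C)C(C)(C)C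
F7 | step 5 | C13–C23 enynol (C20–C21 alkyne; 19-OH; 15-OBoc; 13,14-O-isopropylidene) | CCC#C[C@H](O)/C=C/C[C@H](OC(=O)OC(C)(C)C)[C@H]1COC(C)(C)O1
F8 | step 5 | (Z)-C21 triethoxysilyl dienol | CC/C([Si](OCC)(OCC)OCC)=C/[C@H](O)/C=C/C[C@H](OC(=O)OC(C)(C)C)[C@H]1COC(C)(C)O1
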